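The earlier runs and the new flask are simulated from invented constants; the scatter is artificial.

The alder run, charged with 0.48 M of free monomer, holds 0.101 M of monomer in chains at its first reading, and the ash run, charged with 2.3 M, holds 0.0920 M at its first, both near the 85 mM of initiator, so I take it that each initiator quickly starts one chain and reckon onward from that burst.

| setting | alder | ash | Thursday's | Monday's | Friday's |
|---|---|---|---|---|---|
| free monomer | 0.48 M | 2.3 M | 0.50 M | 1.0 M | 2.0 M |
| initiator | 85 mM | 85 mM | 85 mM | 85 mM | 85 mM |
| remark | run made earlier | run made earlier |  |  |  |
| time |  |  | 2.0 h | 2.0 h | 2.0 h |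

| run | time / min | monomer in chains / % | side product / % |
|---|---|---|---|
| alder | 25.0 | 21 | 2 |
| alder | 50.0 | 22 | 5 |
| alder | 80.0 | 25 | 10 |
| alder | 90.0 | 26 | 8 |
| alder | 120 | 27 | 12 |
| ash | 10.0 | 4 | 2 |
| ash | 20.0 | 4 | 3 |
| ash | 30.0 | 9 | 8 |
| ash | 60.0 | 8 | 11 |
| ash | 120 | 9 | 27 |

(readings scatter by 1.5 percentage points)

1. share of monomer in chains in all that became monomer in chains or side product for Thursday's, Monday's, Friday's, in this order
2. how that number moves from the first to the last of them (rises all the way / hardly changes / rises, then falls / falls all the way / falls, then rises)

- percentages count the free monomer that a species holds: one side product counts as two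
- "hardly changes" means that all values lie within two and a half points (for a concentration: within two and a half percent of the largest)

I assume that free monomer, at concentration M, feeds chains at a rate proportional to M and also consumes monomer in chains, U, at a rate proportional to M times U. Then U climbs towards a ceiling U*, the concentration of monomer in chains at which making equals using up, and made over used equals U*/U. Each side product counts twice what it takes from chains, so with ΔO its gain, ΔU the net gain in chains and Ū the mean of U, U* = Ū(1 + 2ΔU/ΔO). Between its first and last readings, the alder run gains 0.0288 M in chains and 0.0480 M in side product around a mean of 0.115 M, so U* reads 0.253 M, a reading that carries the scatter; the ash run's last 0.207 M stands a little lower than that.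

The gap U* − U then closes pseudo-first-order, at a rate proportional to M. By 2.0 h, alder has lost 39.0% of its free monomer and ash 36.0%, so I let the logarithm of the gap scale with the charge, and alder gives 0.641 M⁻¹. Starting from the burst, U at 2.0 h comes to 0.131 M, 0.165 M and 0.207 M for Thursday's, Monday's and Friday's. Dividing by the mean of those two losses, 37.5% of each charge, I expect shares of 70.0%, 43.9% and 27.6%.

The forecast says 69%, 49%, 29%, falls all the way, in its words “The share therefore falls steadily.”, and its Monday's figure is higher than mine.

The flasks give 65.8%, 48.1% and 30.9%, a share that falls all the way.

    free monomer + monomer in chains → side product (k = 0.470 M⁻¹ h⁻¹)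
    free monomer + living end → monomer in chains + living end, rate k2*[living end]*[free monomer] (k = 1.50 M⁻¹ h⁻¹)
    free monomer + initiator → living end + monomer in chains (k = 19.0 M⁻¹ h⁻¹)

Thursday's flask makes monomer in chains 2.44 times faster than it uses it up at 0.971 h and 2.01 times faster at 2.00 h, each step taken net, while my ceiling over Thursday's 0.135 M at that time gives 1.87. Held against Friday's charge, the ceiling comes to 12.7%, and Friday's flask after 20.0 h holds 13.4% as monomer in chains.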